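All runs are simulated for substances that don't exist.

Percentage points of target gained over a stretch of fixed length are the unit to start from: a gain can be read without knowing where the curve ends.

| flask | starting material | capture agent | catalyst | remark | time |
|---|---|---|---|---|---|
| ash | 0.013 M | 0.020 M | 0.1 mol% | run made earlier |  |
| elm | 0.030 M | 0.020 M | 0.1 mol% | run made earlier |  |
| flask | 0.020 M | 0.0200 M | 0.1 mol% |  | 40 min |

| run | time / min | target / % |
|---|---|---|
| ash | 3.00 | 1.7 |
| ash | 5.00 | 4.5 |
| ash | 8.00 | 10.0 |
| ash | 12.0 | 19.0 |
| ash | 15.0 | 24.5 |
| ash | 25.0 | 43.7 |
| ash | 40.0 | 62.9 |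
| elm | 6.00 | 11.0 |
| elm | 12.0 | 28.5 |
| elm | 15.0 | 35.8 |
| elm | 25.0 | 56.2 |
| elm | 30.0 | 63.1 |
| elm | 40.0 | 73.9 |

(scatter of a reading: 0.3 percentage points)

- amount of target in percent of the starting material charged, at 4.0 min, 15 min and 40 min

*How fast does the tail run?* In the elm run the target gains 20 percentage points from 15.0 min to 25.0 min, and 11 points over an equal stretch starting 15.0 min later, a factor of 0.529. If gains shrink steadily, the slow clock, the time in which the late gain halves, is 16.3 min.

*Where does the tail end?* Adding the shrinking gains to the last readings, the ash run ends near 84.5% and the elm run near 93.8%.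

*Why short of the whole charge?* My guess is that capture agent, equal in both runs, competes with catalyst, which grows with the charge. From the ash run to the elm run the ratio of lost to won falls by a factor of 2.78 while the charge rises by a factor of 2.31, a loose fit. Scaling both by charge and averaging puts this flask's end near 90.2%.

*But the clock ignores the start?* Yes, so each run needs a delay behind a pure clock curve: 7.83 min for ash and 3.44 min for elm, a ratio of 2.28, close to the ratio of the charges taken the other way round. This flask gets 5.13 min, and so I commit to 30.9% at 15 min and 69.7% at 40 min.

*And inside the delay?* There I scale the ash reading at 5.00 min by time squared and by charge, which gives 4.43% at 4.0 min.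

The forecast, seeing plots that “go straight after an induction period”, gave 4.5%, 30.5% and 69%. The flask gives 4.41%, 30.9% and 69.8%.

    starting material → open intermediate (k = 7.41 × 10⁻⁴ /s)
    catalyst + open intermediate → catalyst + target (k = 139 /M/s)
    open intermediate + capture agent → trapped intermediate (k = 0.0166 /M/s)

In this flask the open intermediate stands at 11.4% at 4.00 min and 5.31% at 40.0 min; by the catalyst path alone, other concentrations as charged, its half-life is 4.2 min, shorter than the slow clock of 16.3 min read off the elm run, while by the capture path alone it is 35 min. At 40.0 min the catalyst path uses 9.1 times as much open intermediate as the capture path, and at 400 min the flask holds target 89.8% and trapped intermediate 10.2%.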